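**Plan**

1. Arene numbering used here: C1 carries the carbinol, C2 the methoxy group, C4 the methyl group. The retrosynthesis first cuts the two ester C–O bonds (triol 18), then opens the benzene ring across C3–C4 and C5–C6.
2. The feature that allows this cut: C4 with its methyl group and the unsubstituted neighbour C5 form a propyne-derived two-carbon unit. C3, C2, C1 and C6 form a buta-1,3-diene whose two inner carbons already hold the methoxy group and the protected carbinol.
3. The diene is cut at its central C1–C2 bond into (1-methoxyethenyl)ZnCl and an enol triflate. The triflate comes from the methyl ketone made by adding a 1-alkoxyethenyl anion (acetyl anion equivalent) to 2,2-dimethyl-1,3-dioxan-5-one.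
4. Forward: the side chain and diene are assembled first (steps 1–4). The only carbocycle then arises by cycloaddition with the sulfonyl-activated propyne 14 (step 6) and is aromatised by loss of sulfinic acid (step 7). Deprotection and double acylation finish (steps 8–9).
5. The target has no stereogenic centre, since the carbinol carbon bears two identical acyloxymethyl arms. The only selectivity to secure is the orientation of the cycloaddition, which the methoxy group dictates.

Key step: step 6

Remark: the propyne unit is brought in as an alkynyl sulfone and not as a nitroalkene. A secondary nitro group without an acidifying β-substituent is expected only to form its nitronate with amine bases, whereas a sulfonyl group on a cyclohexadiene can leave with aromatisation.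

**Step 1**
Reactants: 1 2,2-dimethyl-1,3-dioxan-5-one; 2 ethoxyethene
Product: 5 1-(5-hydroxy-2,2-dimethyl-1,3-dioxan-5-yl)ethan-1-one, via 1-ethoxyvinyllithium 3 (not isolated), via enol ether carbinol 4 (not isolated)
Conditions: 2 (2.5 equiv), t-BuLi (1.5 equiv), THF, −78 → 0 °C; 1, −78 °C; then 0.1 M aq. HCl, 0 °C; NaHCO3
Reagents that add atoms: water, O
Why: Deprotonation of the vinyl ether at its oxygen-bearing carbon gives an acetyl anion equivalent that undergoes 1,2-addition to the ketone, and cold dilute acid should hydrolyse the resulting 1-ethoxyethenyl carbinol (enol ether hydrolysis) much faster than the isopropylidene acetal; the ethyl ether is used because its alkoxy group is lost in this step and ethoxyethene is an easily handled liquid.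

**Step 2**
Reactants: 5 1-(5-hydroxy-2,2-dimethyl-1,3-dioxan-5-yl)ethan-1-one
Product: 6 1-[2,2-dimethyl-5-(trimethylsilyloxy)-1,3-dioxan-5-yl]ethan-1-one
Conditions: 1-(trimethylsilyl)imidazole (1.5 equiv), CH2Cl2, 23 °C
Reagents that add atoms: 1-(trimethylsilyl)imidazole, C[Si](C)(C)n1ccnc1
Why: O-Silylation with this neutral silyl donor caps even tertiary hydroxyls without added base, so the methyl ketone is not enolised and the acetal is untouched.

**Step 3**
Reactants: 6 1-[2,2-dimethyl-5-(trimethylsilyloxy)-1,3-dioxan-5-yl]ethan-1-one
Product: 8 1-[2,2-dimethyl-5-(trimethylsilyloxy)-1,3-dioxan-5-yl]ethenyl trifluoromethanesulfonate, via lithium enolate 7 (not isolated)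
Conditions: LiN(SiMe3)2 (1.1 equiv), THF, −78 °C; N-(5-chloropyridin-2-yl)-N-(trifluoromethanesulfonyl)trifluoromethanesulfonamide (1.1 equiv), −78 → −30 °C
Reagents that add atoms: N-(5-chloropyridin-2-yl)-1,1,1-trifluoro-N-(trifluoromethanesulfonyl)methanesulfonamide, FC(F)(F)S(=O)(=O)N(c1ccc(Cl)cn1)S(=O)(=O)C(F)(F)F
Why: The ketone can enolise only towards its methyl group because the other α-carbon is quaternary, and O-sulfonylation of the lithium enolate with an N-heteroaryl triflimide at low temperature is the standard enol triflate synthesis, the cold conditions also holding back silyl migration to the enolate oxygen.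

**Step 4**
Reactants: 8 1-[2,2-dimethyl-5-(trimethylsilyloxy)-1,3-dioxan-5-yl]ethenyl trifluoromethanesulfonate; 9 methoxyethene
Product: 12 5-(3-methoxybuta-1,3-dien-2-yl)-2,2-dimethyl-5-(trimethylsilyloxy)-1,3-dioxane, via 1-methoxyvinyllithium 10 (not isolated), via alkenylzinc chloride 11 (not isolated)
Conditions: 9 (3 equiv, condensed at −78 °C), t-BuLi (2 equiv), THF, −78 → 0 °C; ZnCl2 (2 equiv), 0 → 23 °C; 8, Pd(PPh3)4 (5 mol %), THF, 23 → 45 °C; NaHCO3 work-up, Et3N-washed SiO2
Reagents that add atoms: none
Why: Negishi coupling of an α-alkoxyalkenylzinc chloride with an alkenyl electrophile under Pd(PPh3)4 catalysis is an established route to 2-alkoxybuta-1,3-dienes, the methyl ether that the target retains is introduced here from methoxyethene, and the mild zinc reagent should leave the silyl ether and the acetal alone.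

**Step 5**
Reactants: 13 trimethyl(prop-1-yn-1-yl)silane
Product: 14 1-methyl-4-(prop-1-yn-1-ylsulfonyl)benzene
Conditions: TsCl (1.1 equiv), AlCl3 (1.1 equiv), CH2Cl2, 0 → 23 °C
Reagents that add atoms: 4-methylbenzenesulfonyl chloride, Cc1ccc(cc1)S(Cl)(=O)=O
Why: The AlCl3-activated sulfonyl chloride attacks the silicon-bearing alkyne carbon through a β-silyl-stabilised vinyl cation and chloride then removes the silyl group, a Friedel–Crafts-type ipso-sulfonylation of alkynylsilanes that is the usual entry to acetylenic sulfones.

**Step 6**
Reactants: 12 5-(3-methoxybuta-1,3-dien-2-yl)-2,2-dimethyl-5-(trimethylsilyloxy)-1,3-dioxane; 14 1-methyl-4-(prop-1-yn-1-ylsulfonyl)benzene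
Product: 15 5-[2-methoxy-4-methyl-5-(4-methylbenzenesulfonyl)cyclohexa-1,4-dien-1-yl]-2,2-dimethyl-5-(trimethylsilyloxy)-1,3-dioxane
Conditions: 14 (1.3 equiv), BHT (cat.), PhMe, 110 °C, sealed tube (base-washed glass)
Reagents that add atoms: none
Why: The electron-rich s-cis diene adds through its HOMO to the sulfonyl-lowered LUMO of the alkyne in a concerted, asynchronous, suprafacial thermal [4+2] cycloaddition that forms the C3–C4 and C5–C6 bonds of the future arene. The closest known reaction type is the Diels–Alder reaction of acetylenic sulfones with 2-alkoxy- and 2-silyloxybuta-1,3-dienes, in which the sulfone serves as a removable activator of the alkyne. The six-membered carbocycle closes in this intermolecular [4+2] mode, the two diene termini bonding to the two alkyne carbons, and it emerges as a cyclohexa-1,4-diene that needs only loss of sulfinic acid to become the arene. No stereocentre is formed, because the two new sp3 carbons are CH2 groups and the other four ring carbons are sp2. The step needs regiocontrol, and the substrate secures it: the methoxy group places the largest HOMO coefficient on the adjacent terminal CH2, which bonds to the methyl-bearing β-carbon of the alkynyl sulfone (largest LUMO coefficient), so that methyl ends meta and sulfonyl para to methoxy. The alkyl substituent on the other inner diene carbon is a far weaker donor and should not reverse this orientation.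

**Step 7**
Reactants: 15 5-[2-methoxy-4-methyl-5-(4-methylbenzenesulfonyl)cyclohexa-1,4-dien-1-yl]-2,2-dimethyl-5-(trimethylsilyloxy)-1,3-dioxane
Product: 17 5-(2-methoxy-4-methylphenyl)-2,2-dimethyl-5-(trimethylsilyloxy)-1,3-dioxane, via allylic sulfone 16 (not isolated)
Conditions: DBU (2 equiv), MeCN, 23 → 60 °C
Reagents that add atoms: none
Why: DBU is known to shift vinyl sulfones to allylic sulfones through the sulfonyl-stabilised (here doubly allylic) carbanion, and once the sulfonyl group sits on an sp3 carbon of cyclohexa-1,3-diene 16 the 1,2-loss of sulfinate is driven by aromatisation (eliminative aromatisation), so no oxidant is required.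

**Step 8**
Reactants: 17 5-(2-methoxy-4-methylphenyl)-2,2-dimethyl-5-(trimethylsilyloxy)-1,3-dioxane
Product: 18 2-(2-methoxy-4-methylphenyl)propane-1,2,3-triol
Conditions: AcOH/THF/H2O (3:1:1), 40 °C
Reagents that add atoms: none
Why: Aqueous acetic acid hydrolyses both the isopropylidene acetal and the trimethylsilyl ether (acetal and silyl ether hydrolysis) while being too weakly acidic to ionise the tertiary benzylic carbinol.

**Step 9**
Reactants: 18 2-(2-methoxy-4-methylphenyl)propane-1,2,3-triol
Product: 19 2-hydroxy-2-(2-methoxy-4-methylphenyl)propane-1,3-diyl bis(2-methylpropanoate)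
Conditions: (i-PrCO)2O (2.4 equiv), Et3N, DMAP (5 mol %), CH2Cl2, 0 → 23 °C
Reagents that add atoms: 2-methylpropanoic anhydride, CC(C)C(=O)OC(=O)C(C)C
Why: DMAP-catalysed acylation with an anhydride esterifies the two primary hydroxyls, whereas the tertiary benzylic hydroxyl is too hindered to react with a slight excess of reagent at this temperature (chemoselective esterification).

**Compound list**

1 | 2,2-dimethyl-1,3-dioxan-5-one | CC1(C)OCC(=O)CO1 | starting material
2 | ethoxyethene (ethyl vinyl ether) | CCOC=C | starting material
3 | (1-ethoxyethenyl)lithium (1-ethoxyvinyllithium) | [Li]C(=C)OCC | intermediate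
4 | 5-(1-ethoxyethenyl)-2,2-dimethyl-1,3-dioxan-5-ol (formed as its lithium alkoxide) | C=C(OCC)C1(O)COC(C)(C)OC1 | intermediate
5 | 1-(5-hydroxy-2,2-dimethyl-1,3-dioxan-5-yl)ethan-1-one | CC(=O)C1(O)COC(C)(C)OC1 | intermediate
6 | 1-[2,2-dimethyl-5-(trimethylsilyloxy)-1,3-dioxan-5-yl]ethan-1-one | CC(=O)C1(O[Si](C)(C)C)COC(C)(C)OC1 | intermediate
7 | lithium 1-[2,2-dimethyl-5-(trimethylsilyloxy)-1,3-dioxan-5-yl]ethen-1-olate | [Li]OC(=C)C1(O[Si](C)(C)C)COC(C)(C)OC1 | intermediate
8 | 1-[2,2-dimethyl-5-(trimethylsilyloxy)-1,3-dioxan-5-yl]ethenyl trifluoromethanesulfonate | C=C(OS(=O)(=O)C(F)(F)F)C1(O[Si](C)(C)C)COC(C)(C)OC1 | intermediate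
9 | methoxyethene (methyl vinyl ether) | COC=C | starting material
10 | (1-methoxyethenyl)lithium (1-methoxyvinyllithium) | [Li]C(=C)OC | intermediate
11 | chloro(1-methoxyethenyl)zinc | COC(=C)[Zn]Cl | intermediate
12 | 5-(3-methoxybuta-1,3-dien-2-yl)-2,2-dimethyl-5-(trimethylsilyloxy)-1,3-dioxane | C=C(OC)C(=C)C1(O[Si](C)(C)C)COC(C)(C)OC1 | intermediate
13 | trimethyl(prop-1-yn-1-yl)silane | CC#C[Si](C)(C)C | starting material
14 | 1-methyl-4-(prop-1-yn-1-ylsulfonyl)benzene | CC#CS(=O)(=O)c1ccc(C)cc1 | intermediate
15 | 5-[2-methoxy-4-methyl-5-(4-methylbenzenesulfonyl)cyclohexa-1,4-dien-1-yl]-2,2-dimethyl-5-(trimethylsilyloxy)-1,3-dioxane | COC1=C(C2(O[Si](C)(C)C)COC(C)(C)OC2)CC(S(=O)(=O)c2ccc(C)cc2)=C(C)C1 | intermediate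
16 | 5-[2-methoxy-4-methyl-5-(4-methylbenzenesulfonyl)cyclohexa-1,3-dien-1-yl]-2,2-dimethyl-5-(trimethylsilyloxy)-1,3-dioxane (racemic) | COC1=C(C2(O[Si](C)(C)C)COC(C)(C)OC2)CC(S(=O)(=O)c2ccc(C)cc2)C(C)=C1 | intermediate
17 | 5-(2-methoxy-4-methylphenyl)-2,2-dimethyl-5-(trimethylsilyloxy)-1,3-dioxane | COc1cc(C)ccc1C1(O[Si](C)(C)C)COC(C)(C)OC1 | intermediate
18 | 2-(2-methoxy-4-methylphenyl)propane-1,2,3-triol | COc1cc(C)ccc1C(O)(CO)CO | intermediate
19 | 2-hydroxy-2-(2-methoxy-4-methylphenyl)propane-1,3-diyl bis(2-methylpropanoate) (achiral) | COc1cc(C)ccc1C(O)(COC(=O)C(C)C)COC(=O)C(C)C | target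

**Step count and risks**

Total step count: 9.
Longest linear sequence: 8 steps (1 → 5 → 6 → 8 → 12 → 15 → 17 → 18 → 19); step 5 is a one-step side branch.

The three steps most likely to fail:

**Step 6.** The cycloaddition of a disubstituted alkyne to a diene with a quaternary substituent may be slow. Thermal polymerisation or acid-triggered hydrolysis of the enol ether diene could then outrun ring formation, and regiocontrol could erode at the temperature required. The fallback sets out from diene 12, keeps the ring-forming bonds, and exchanges the alkyne for a more reactive and less hindered allene. Sodium 4-methylbenzenesulfinate and 3-bromoprop-1-yne in DMF at 23 °C should give 1-methyl-4-(prop-2-yn-1-ylsulfonyl)benzene F1. Et3N (cat.) in CH2Cl2 should isomerise it to 1-methyl-4-(propa-1,2-dien-1-ylsulfonyl)benzene F2. This allene should add to 12 across its sulfonyl-bearing double bond in PhMe at 60–80 °C, the central allene carbon bonding to the CH2 next to the methoxy-bearing carbon, which would give 5-[2-methoxy-4-methylidene-5-(4-methylbenzenesulfonyl)cyclohex-1-en-1-yl]-2,2-dimethyl-5-(trimethylsilyloxy)-1,3-dioxane F3 (racemic). DBU in MeCN should then move the exocyclic double bond into the ring, which gives 16, and loss of sulfinate returns the material to the route at arene 17.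

**Step 7.** The double-bond migration may stall at a conjugated dienyl sulfone. Alternatively the delocalised carbanion may expel the neighbouring silyloxy group (vinylogous β-elimination) instead of being protonated on carbon. The fallback sets out from 15 and separates desulfonylation from aromatisation. Reductive cleavage of the vinyl sulfone with Na(Hg) (6% Na) and Na2HPO4 in MeOH/THF at −20 °C should give 5-(2-methoxy-4-methylcyclohexa-1,4-dien-1-yl)-2,2-dimethyl-5-(trimethylsilyloxy)-1,3-dioxane F4. Dehydrogenation of this cyclohexa-1,4-diene with DDQ (1.1 equiv) in PhMe at 0 → 23 °C returns the route at arene 17.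

**Step 4.** Oxidative addition into the hindered enol triflate may be slow, the alkenylpalladium intermediate may undergo β-oxygen elimination, and the methoxydiene may hydrolyse during isolation. The fallback sets out from triflate 8 and builds the enol ether by carbonyl methylenation instead of cross-coupling. Methoxycarbonylation with Pd(OAc)2/PPh3 (CO 1 atm, MeOH, Et3N, DMF, 40 °C) should give methyl 2-[2,2-dimethyl-5-(trimethylsilyloxy)-1,3-dioxan-5-yl]prop-2-enoate F5. Petasis methylenation of the ester carbonyl with Cp2TiMe2 in PhMe at 65 °C returns the route at diene 12.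

**Further compounds**

F1 | step 6 | 1-methyl-4-(prop-2-yn-1-ylsulfonyl)benzene | C#CCS(=O)(=O)c1ccc(C)cc1
F2 | step 6 | 1-methyl-4-(propa-1,2-dien-1-ylsulfonyl)benzene | C=C=CS(=O)(=O)c1ccc(C)cc1
F3 | step 6 | 5-[2-methoxy-4-methylidene-5-(4-methylbenzenesulfonyl)cyclohex-1-en-1-yl]-2,2-dimethyl-5-(trimethylsilyloxy)-1,3-dioxane (racemic) | COC1=C(C2(O[Si](C)(C)C)COC(C)(C)OC2)CC(S(=O)(=O)c2ccc(C)cc2)C(=C)C1
F4 | step 7 | 5-(2-methoxy-4-methylcyclohexa-1,4-dien-1-yl)-2,2-dimethyl-5-(trimethylsilyloxy)-1,3-dioxane | COC1=C(C2(O[Si](C)(C)C)COC(C)(C)OC2)CC=C(C)C1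
F5 | step 4 | methyl 2-[2,2-dimethyl-5-(trimethylsilyloxy)-1,3-dioxan-5-yl]prop-2-enoate | C=C(C(=O)OC)C1(O[Si](C)(C)C)COC(C)(C)OC1
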